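(The readings are calculated for substances that don't exist; noise was put on by code.)

The delta run, with half the Z of your flask and the same G, shows Z falling from 95% at 10.0 min to 45% at 80.0 min. After the feed in that run, Q and Z together stay near the whole charge.

- delta: Z 0.034 M (fed, over 10 min); G 6.8 mM; run made earlier
- flask: Z 0.068 M (fed, over 10 min); G 6.8 mM; time 4.0 h

delta run (percent of the Z charged)

| time / min | Q / % | Z / % |
|---|---|---|
| 6.00 | 3 | 57 |
| 10.0 | 4 | 95 |
| 15.0 | 12 | 84 |
| 25.0 | 22 | 79 |
| 40.0 | 35 | 67 |
| 80.0 | 56 | 45 |

(readings scatter by 2 percentage points)

- the numbers in the tables scatter with a standard deviation of 2 percentage points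
- percentages count the whole charge, also what has not yet gone in

- amount of Q in percent of the Z charged, at 50 min, 2.0 h and 4.0 h

Take the first-order case (pseudo-first-order, with a steady number of growing centres) as the zero of the scale. Each Z then has the same chance of going per minute, so the percent curve does not depend on the charge. Your measure is the effective half-life: the time in which Z in percent would halve if its fall were first order. The two delta readings give 64.9 min, as a reading with its scatter.

My own reckoning for your flask starts the clock at mid-feed, 5.00 min. By 4.0 h it has passed 3.62 half-lives, so I put Q at that time at 91.9%, as an estimate.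

The forecast gives 40%, 71% and 90%, the last a little lower than mine. Its ground is “first-order kinetics do not depend on the Z charge”.

The flask gives 41.1%, 65.4% and 80.0%.

    2 L → J (k = 2.00 L mol⁻¹ min⁻¹)
    Z + L → Q + L, rate k2*[L]*[Z] (k = 2.80 L mol⁻¹ min⁻¹)
    Z + G → L + Q (k = 2.10 L mol⁻¹ min⁻¹)
    G ⇌ X (K = 1.50, k = 0.0310 min⁻¹)

In your flask the living ends L go from 0.00275 M at 0.167 h to 0.00120 M at 4.00 h. Z in your flask stands at 20.0% at 4.00 h, so its effective half-life from mid-feed to that time is 101 min, longer than the 64.9 min read between 10.0 min and 80.0 min in the delta run. The same flask with twice the G reaches Q 90.8%, which leaves Z 9.20%. Counted to 4.0 h, that is an effective half-life of 68.3 min.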